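Everything rests on building, not decorating, the hexasubstituted central benzene ring. Going round it: C1 indole A (6-methoxyindol-3-yl), C2 OMe, C3 OMe, C4 indole B (5-hydroxyindol-3-yl), C5 OMe, C6 OMe, so the oxygenated carbons C2 and C5 are para. That is the pattern of a chromium carbene benzannulation: C2 is the carbene carbon, C3=C4 its methoxyalkenyl arm, C6≡C1 an ynol ether, C5 a CO ligand. One operation forms C1–C2, C5–C6 and C4–C5 and closes the ring with all six substituents placed. The precursors are an N-tosyl (Z)-1-methoxy-2-(indol-3-yl)ethenyl methoxycarbene complex of Cr(CO)5 and an N-tosyl 3-(methoxyethynyl)indole.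

Key step: step 8

Design remarks (Ts, tosyl = 4-methylbenzenesulfonyl)
- **Tosyl on both indole nitrogens instead of a trialkylsilyl group.** An N-silyl indol-3-yl group is a vinylogous amino donor.
  - On the alkyne it would polarise the triple bond against the methoxy group.
  - On the alkenyl arm it would give a push–pull complex with a deactivated carbene carbon and tightly held CO ligands. Such complexes tend to close five-membered rings without CO uptake.
- **Chromium is not introduced through an alpha-lithiated enol ether.**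
  - An alkyllithium strong enough for that deprotonation also metalates the OCH2Ph group and indole C2, and it can eliminate methoxide.
  - A methoxymethylene olefination also leaves the alkene geometry open.
  - The (Z)-alkene is therefore fixed at the ester stage, and the acylchromate is made from the acid chloride and Na2Cr(CO)5.
- **Stereochemistry.** The target has no stereocentre. The only stereochemical element of the route is the (Z)-alkene, which is erased on aromatisation.
- **Assumption.** The minor (E) isomer formed in the olefination is removed by chromatography.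

Step 1
Reactants: 1 5-(benzyloxy)-1H-indole-3-carbaldehyde
Product: 2 5-(benzyloxy)-1-tosylindole-3-carbaldehyde
Conditions: TsCl, Et3N, DMAP (cat.), CH2Cl2, 20 °C
Reagents that add atoms: 4-toluenesulfonyl chloride, Cc1ccc(cc1)S(=O)(=O)Cl
Why: N-Sulfonylation of the acidic NH of a 3-formylindole by DMAP-catalysed sulfonyl transfer is routine, makes the aldehyde more electrophilic for step 2 and installs the acceptor group that later damps the donor push of indole B.

Step 2
Reactants: 2 5-(benzyloxy)-1-tosylindole-3-carbaldehyde; 3 methyl 2-(dimethoxyphosphoryl)-2-methoxyacetate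
Product: 4 methyl (Z)-3-[5-(benzyloxy)-1-tosylindol-3-yl]-2-methoxyprop-2-enoate
Conditions: 3 (1.3 equiv), NaH, THF, 0 → 20 °C; chromatography
Reagents that add atoms: none
Why: Horner–Wadsworth–Emmons olefination of a non-enolisable aryl aldehyde with a stabilised alpha-methoxyphosphonate anion, in which reversible addition and elimination should place the bulky indolyl group trans to the ester, that is cis to OMe, giving mainly the (Z)-alkene (no stereocentre is formed).

Step 3
Reactants: 4 methyl (Z)-3-[5-(benzyloxy)-1-tosylindol-3-yl]-2-methoxyprop-2-enoate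
Product: 5 (Z)-3-[5-(benzyloxy)-1-tosylindol-3-yl]-2-methoxyprop-2-enoic acid
Conditions: Me3SnOH (5 equiv), 1,2-dichloroethane, 80 °C; wash with 5% aq HCl
Reagents that add atoms: trimethyltin hydroxide, C[Sn](C)(C)O
Why: Mild ester hydrolysis with Me3SnOH, helped by coordination of tin to the alpha-methoxy oxygen, cleaves the methyl ester under nearly neutral conditions, so that the base-labile N-tosyl group, the benzyl ether and the alkene geometry are kept.

Step 4
Reactants: 5 (Z)-3-[5-(benzyloxy)-1-tosylindol-3-yl]-2-methoxyprop-2-enoic acid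
Product: 6 (Z)-3-[5-(benzyloxy)-1-tosylindol-3-yl]-2-methoxyprop-2-enoyl chloride
Conditions: (COCl)2 (1.5 equiv), DMF (cat.), CH2Cl2, 0 → 20 °C; evaporate, use crude
Reagents that add atoms: oxalyl chloride, O=C(Cl)C(=O)Cl
Why: Acid chloride formation through the Vilsmeier-type chloroiminium catalyst gives only gaseous by-products, and in the (Z)-isomer the acyl chloride points away from the indole, which rules out intramolecular Friedel–Crafts acylation.

Step 5
Reactants: 6 (Z)-3-[5-(benzyloxy)-1-tosylindol-3-yl]-2-methoxyprop-2-enoyl chloride; 7 chromium hexacarbonyl Cr(CO)6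
Product: 10 pentacarbonyl[(2Z)-3-(5-benzyloxy-1-tosylindol-3-yl)-1,2-dimethoxyprop-2-en-1-ylidene]chromium, via disodium pentacarbonylchromate 8 (not isolated), via sodium acylchromate 9 (not isolated)
Conditions: 7 (1.3 equiv), NaC10H8 (2.5 equiv), THF, −78 → 0 °C; 6, THF, −78 → 0 °C; evaporate; Me3OBF4, CH2Cl2, 0 °C
Reagents that add atoms: trimethyloxonium tetrafluoroborate, C[O+](C)C.F[B-](F)(F)F
Why: Acid chloride route to Fischer carbene complexes, in which the strongly nucleophilic pentacarbonylchromate dianion substitutes the acyl chloride far faster than it can add to the donor-deactivated and hindered beta-carbon, and O-methylation of the acylchromate with Me3OBF4 gives the methoxycarbene complex without any strong base touching the benzyl ether, indole C2 or the enol ether.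

Step 6
Reactants: 11 6-methoxy-1H-indole
Product: 13 3-iodo-6-methoxy-1-tosylindole, via 3-iodo-6-methoxyindole 12 (not isolated)
Conditions: I2, KOH (3.5 equiv), DMF, 20 °C; then TsCl, 0 → 20 °C
Reagents that add atoms: iodine, [I][I]; 4-toluenesulfonyl chloride, Cc1ccc(cc1)S(=O)(=O)Cl
Why: Electrophilic iodination of the indolyl anion at its most nucleophilic carbon C3 is followed in the same flask by N-sulfonylation, which turns the light- and acid-sensitive 3-iodoindole directly into a stable aryl iodide.

Step 7
Reactants: 14 chloroacetaldehyde dimethyl acetal; 13 3-iodo-6-methoxy-1-tosylindole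
Product: 17 6-methoxy-3-(methoxyethynyl)-1-tosylindole, via lithium methoxyacetylide 15 (not isolated), via methoxyethynylzinc chloride 16 (not isolated)
Conditions: 14 (2 equiv), LiNEt2 (from Et2NH and n-BuLi, 3 equiv per 14), THF, −10 → 20 °C; ZnCl2 (2 equiv per 14), 0 °C; 13, Pd(PPh3)4 (5 mol %), 20 → 40 °C; chromatography on Et3N-deactivated silica
Reagents that add atoms: none
Why: Twofold elimination (HCl, then MeOH) from the chloroacetal with three equivalents of amide base delivers lithium methoxyacetylide, and after transmetalation to zinc a Negishi coupling (oxidative addition of the C3–I bond to zerovalent palladium, transmetalation, reductive elimination) joins it to indole A under non-acidic conditions that an ynol ether tolerates.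

Step 8
Reactants: 10 pentacarbonyl[(2Z)-3-(5-benzyloxy-1-tosylindol-3-yl)-1,2-dimethoxyprop-2-en-1-ylidene]chromium; 17 6-methoxy-3-(methoxyethynyl)-1-tosylindole
Product: 21 6-[5-(benzyloxy)-1-tosylindol-3-yl]-2,4,5-trimethoxy-3-(6-methoxy-1-tosylindol-3-yl)phenol, via dienylcarbene complex 18 (not isolated), via dienylketene complex 19 (not isolated), via tricarbonylchromium arene complex 20 (not isolated)
Conditions: 10 (1.0 equiv), 17 (1.3 equiv), THF (0.1 mol/L), Ar, 50 °C; then hν (>350 nm), Ar, 20 °C; then air, MeCN, 20 °C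
Reagents that add atoms: none
Why: Proposed new method: the oxygen-polarised alkyne carbon that bears indole A attacks the electrophilic carbene carbon of 10 and the resulting chromacyclobutene opens to dienylcarbene 18, in which the former C–OMe alkyne carbon is the new oxygen-stabilised carbene centre, and thermal or light-driven migration of one CO ligand onto that carbon gives the chromium-bound dienylketene 19. The closest known reaction types are the Dötz benzannulation of alpha-alkoxyalkenyl methoxycarbene complexes with internal alkynes, the regiodefined insertion of ynamines and alkoxyalkynes into Fischer carbene complexes, and the photochemical carbonylative cyclisation of dienylcarbene complexes to ortho-alkoxyphenols, but their combination with an aryl ynol ether has not been shown. The single ring (the six-membered central benzene) closes by a six-electron disrotatory electrocyclisation of 19, C4 bonding to the ketene carbon C5, followed by enolisation to the phenol held as 20, which air demetalates. No stereocentre is created, and the (Z) geometry of 10 only serves to put hydrogen rather than indole B on the inside of the closing triene. The selectivity needed is the orientation of alkyne insertion (C1 to C2, not C6 to C2), against the usual steric rule that places the larger alkyne substituent next to the CO-derived carbon. It is secured by electronic matching, since both N-tosyl groups switch off the competing donor push of the indoles, so that only the methoxy oxygen polarises the triple bond of 17 while the carbene carbon of 10 stays electrophilic and its CO ligands stay labile.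

Step 9
Reactants: 21 6-[5-(benzyloxy)-1-tosylindol-3-yl]-2,4,5-trimethoxy-3-(6-methoxy-1-tosylindol-3-yl)phenol
Product: 22 5-(benzyloxy)-3-[2,3,5,6-tetramethoxy-4-(6-methoxy-1-tosylindol-3-yl)phenyl]-1-tosylindole
Conditions: MeI, K2CO3, DMF, 20 °C
Reagents that add atoms: iodomethane, CI
Why: Williamson ether synthesis on the only acidic OH works because K2CO3 in an aprotic solvent is too weak and non-nucleophilic to touch the N-tosyl groups, and early capping removes the oxidation-prone para-methoxyphenol.

Step 10
Reactants: 22 5-(benzyloxy)-3-[2,3,5,6-tetramethoxy-4-(6-methoxy-1-tosylindol-3-yl)phenyl]-1-tosylindole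
Product: 23 5-(benzyloxy)-3-[2,3,5,6-tetramethoxy-4-(6-methoxy-1H-indol-3-yl)phenyl]-1H-indole
Conditions: Mg turnings, MeOH/THF, 20 °C, ultrasound; aq NH4Cl
Reagents that add atoms: none
Why: Reductive desulfonylation by single-electron transfer from Mg in MeOH cleaves both N–S bonds as sulfinate under mild conditions, avoids the sulfonate esters that could N-alkylate the freed indoles in alkoxide-mediated cleavage, and leaves aryl methyl and benzyl ethers untouched.

Step 11
Reactants: 23 5-(benzyloxy)-3-[2,3,5,6-tetramethoxy-4-(6-methoxy-1H-indol-3-yl)phenyl]-1H-indole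
Product: 24 3-[2,3,5,6-tetramethoxy-4-(6-methoxy-1H-indol-3-yl)phenyl]-1H-indol-5-ol (CNP0234672.0)
Conditions: H2 (1 atm), 10% Pd/C, EtOAc/MeOH, 20 °C
Reagents that add atoms: none
Why: Catalytic hydrogenolysis of the aryl benzyl ether over Pd/C is selective because no other group is reducible under one atmosphere of H2, and it frees the air-sensitive 5-hydroxyindole only in the last step.

Compound list
1 | 5-(benzyloxy)-1H-indole-3-carbaldehyde | O=Cc1c[nH]c2ccc(OCc3ccccc3)cc12 | starting material
2 | 5-(benzyloxy)-1-tosylindole-3-carbaldehyde | O=Cc1cn(S(=O)(=O)c2ccc(C)cc2)c2ccc(OCc3ccccc3)cc12 | intermediate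
3 | methyl 2-(dimethoxyphosphoryl)-2-methoxyacetate (racemic) | COC(C(=O)OC)P(=O)(OC)OC | starting material
4 | methyl (Z)-3-[5-(benzyloxy)-1-tosylindol-3-yl]-2-methoxyprop-2-enoate | COC(=O)/C(OC)=C/c1cn(S(=O)(=O)c2ccc(C)cc2)c2ccc(OCc3ccccc3)cc12 | intermediate
5 | (Z)-3-[5-(benzyloxy)-1-tosylindol-3-yl]-2-methoxyprop-2-enoic acid | OC(=O)/C(OC)=C/c1cn(S(=O)(=O)c2ccc(C)cc2)c2ccc(OCc3ccccc3)cc12 | intermediate
6 | (Z)-3-[5-(benzyloxy)-1-tosylindol-3-yl]-2-methoxyprop-2-enoyl chloride | O=C(Cl)/C(OC)=C/c1cn(S(=O)(=O)c2ccc(C)cc2)c2ccc(OCc3ccccc3)cc12 | intermediate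
7 | chromium hexacarbonyl, Cr(CO)6 | O=C=[Cr](=C=O)(=C=O)(=C=O)(=C=O)=C=O | starting material
8 | disodium pentacarbonylchromate, Na2Cr(CO)5 | [Na+].[Na+].O=C=[Cr-2](=C=O)(=C=O)(=C=O)=C=O | intermediate
9 | sodium pentacarbonyl[(Z)-3-(5-benzyloxy-1-tosylindol-3-yl)-2-methoxyprop-2-enoyl]chromate | [Na+].[O-]C(=[Cr](=C=O)(=C=O)(=C=O)(=C=O)=C=O)/C(OC)=C/c1cn(S(=O)(=O)c2ccc(C)cc2)c2ccc(OCc3ccccc3)cc12 | intermediate
10 | pentacarbonyl[(2Z)-3-(5-benzyloxy-1-tosylindol-3-yl)-1,2-dimethoxyprop-2-en-1-ylidene]chromium (indole B trans to the carbene carbon) | COC(=[Cr](=C=O)(=C=O)(=C=O)(=C=O)=C=O)/C(OC)=C/c1cn(S(=O)(=O)c2ccc(C)cc2)c2ccc(OCc3ccccc3)cc12 | intermediate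
11 | 6-methoxy-1H-indole | COc1ccc2cc[nH]c2c1 | starting material
12 | 3-iodo-6-methoxy-1H-indole | COc1ccc2c(I)c[nH]c2c1 | intermediate
13 | 3-iodo-6-methoxy-1-tosylindole | COc1ccc2c(I)cn(S(=O)(=O)c3ccc(C)cc3)c2c1 | intermediate
14 | chloroacetaldehyde dimethyl acetal (2-chloro-1,1-dimethoxyethane) | COC(CCl)OC | starting material
15 | lithium methoxyacetylide | [Li]C#COC | intermediate
16 | methoxyethynylzinc chloride | COC#C[Zn]Cl | intermediate
17 | 6-methoxy-3-(methoxyethynyl)-1-tosylindole | COC#Cc1cn(S(=O)(=O)c2ccc(C)cc2)c2cc(OC)ccc12 | intermediate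
18 | pentacarbonyl[(2E,4Z)-5-(5-benzyloxy-1-tosylindol-3-yl)-1,3,4-trimethoxy-2-(6-methoxy-1-tosylindol-3-yl)penta-2,4-dien-1-ylidene]chromium | COC(=[Cr](=C=O)(=C=O)(=C=O)(=C=O)=C=O)/C(c1cn(S(=O)(=O)c2ccc(C)cc2)c2cc(OC)ccc12)=C(/OC)\C(OC)=C\c1cn(S(=O)(=O)c2ccc(C)cc2)c2ccc(OCc3ccccc3)cc12 | intermediate
19 | tetracarbonylchromium complex of (3E,5Z)-6-(5-benzyloxy-1-tosylindol-3-yl)-2,4,5-trimethoxy-3-(6-methoxy-1-tosylindol-3-yl)hexa-1,3,5-trien-1-one (metal–ligand bonding not drawn) | COC(=C=O)/C(c1cn(S(=O)(=O)c2ccc(C)cc2)c2cc(OC)ccc12)=C(/OC)\C(OC)=C\c1cn(S(=O)(=O)c2ccc(C)cc2)c2ccc(OCc3ccccc3)cc12.O=C=[Cr](=C=O)(=C=O)=C=O | intermediate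
20 | tricarbonylchromium complex of phenol 21, eta-6 on the central ring (metal–arene bonding not drawn) | Oc1c(OC)c(-c2cn(S(=O)(=O)c3ccc(C)cc3)c3cc(OC)ccc23)c(OC)c(OC)c1-c1cn(S(=O)(=O)c2ccc(C)cc2)c2ccc(OCc3ccccc3)cc12.O=C=[Cr](=C=O)=C=O | intermediate
21 | 6-[5-(benzyloxy)-1-tosylindol-3-yl]-2,4,5-trimethoxy-3-(6-methoxy-1-tosylindol-3-yl)phenol | Oc1c(OC)c(-c2cn(S(=O)(=O)c3ccc(C)cc3)c3cc(OC)ccc23)c(OC)c(OC)c1-c1cn(S(=O)(=O)c2ccc(C)cc2)c2ccc(OCc3ccccc3)cc12 | intermediate
22 | 5-(benzyloxy)-3-[2,3,5,6-tetramethoxy-4-(6-methoxy-1-tosylindol-3-yl)phenyl]-1-tosylindole | COc1c(OC)c(-c2cn(S(=O)(=O)c3ccc(C)cc3)c3cc(OC)ccc23)c(OC)c(OC)c1-c1cn(S(=O)(=O)c2ccc(C)cc2)c2ccc(OCc3ccccc3)cc12 | intermediate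
23 | 5-(benzyloxy)-3-[2,3,5,6-tetramethoxy-4-(6-methoxy-1H-indol-3-yl)phenyl]-1H-indole | COc1c(OC)c(-c2c[nH]c3cc(OC)ccc23)c(OC)c(OC)c1-c1c[nH]c2ccc(OCc3ccccc3)cc12 | intermediate
24 | 3-[2,3,5,6-tetramethoxy-4-(6-methoxy-1H-indol-3-yl)phenyl]-1H-indol-5-ol | COc1ccc2c(-c3c(OC)c(OC)c(-c4c[nH]c5ccc(O)cc45)c(OC)c3OC)c[nH]c2c1 | target

Total step count: 11. Longest linear sequence: 9 (steps 1–5 and 8–11).

Steps most likely to fail

**1. Step 8.**
What may go wrong:
- alkyne insertion in the sterically preferred orientation, with indole A next to the CO-derived carbon;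
- arrest at the oxygen-stabilised dienylcarbene stage;
- ring closure without CO uptake to a five-membered ring;
- chromium-initiated oligomerisation of the electron-rich alkyne.

Fallback (known chemistry; sets out from 11, comes back at 23): the central ring is taken from a quinone instead of being built. Acid-promoted conjugate addition of 11 to 2,5-dichloro-1,4-benzoquinone (HCl, THF) with DDQ reoxidation should give 2,5-dichloro-3-(6-methoxy-1H-indol-3-yl)-1,4-benzoquinone F1. The same addition and reoxidation with commercial 5-benzyloxyindole, at the only free quinone carbon, gives 2-[5-(benzyloxy)-1H-indol-3-yl]-3,6-dichloro-5-(6-methoxy-1H-indol-3-yl)-1,4-benzoquinone F2. NaOMe in MeOH exchanges both vinylogous acyl chlorides to give the corresponding 3,6-dimethoxyquinone F3. Na2S2O4 reduces it to the hydroquinone F4. MeI and K2CO3 in acetone, which do not deprotonate indole NH, methylate both phenols to 23, so that only step 11 remains.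

**2. Step 5.**
What may go wrong:
- electron transfer from the strongly reducing dianion to the enoyl chloride or to the N-sulfonyl group;
- conjugate attack instead of acyl substitution;
- decay of the acylchromate before O-methylation.

Fallback (sets out from 2 and 7, comes back at 10): chromium is put on a simple saturated chain first and the alkene is made last. Methoxymethyllithium F5 (Bu3SnCH2OMe, n-BuLi, THF, −78 °C) adds to a CO ligand of 7 to give lithium pentacarbonyl(methoxyacetyl)chromate F6. Me3OBF4 converts this into pentacarbonyl(1,2-dimethoxyethylidene)chromium F7. The CH-acidic methylene of F7 is then condensed with aldehyde 2 (Et3N, Me3SiCl, Et2O, 20 °C), an aldol-type condensation of Fischer carbene complexes with aromatic aldehydes. The reversible elimination should favour indole B trans to the bulky Cr(CO)5 carbene unit, which is 10.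

**3. Step 7.**
What may go wrong:
- protonation and hydration of the ynol ether during coupling or chromatography;
- sluggish transmetalation in the presence of amine and alkoxide;
- alkyne homocoupling;
- loss of the N-tosyl group to residual methoxide.

Fallback (sets out from 11, comes back at 17): the triple bond is made by elimination on the indole instead of by cross-coupling. Friedel–Crafts acylation of 11 at C3 with methoxyacetyl chloride (Et2AlCl, CH2Cl2, 0 °C) gives 2-methoxy-1-(6-methoxy-1H-indol-3-yl)ethanone F8. N-Tosylation (TsCl, Et3N, DMAP) gives 2-methoxy-1-(6-methoxy-1-tosylindol-3-yl)ethanone F9. The chelated enolate (LiN(SiMe3)2, THF, −78 °C) is trapped with PhNTf2 as (Z)-2-methoxy-1-(6-methoxy-1-tosylindol-3-yl)ethenyl triflate F10. KOtBu at −78 °C then effects anti elimination of triflate to 17.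

Further compounds
F1 | step 8 | 2,5-dichloro-3-(6-methoxy-1H-indol-3-yl)-1,4-benzoquinone | O=C1C=C(Cl)C(=O)C(c2c[nH]c3cc(OC)ccc23)=C1Cl
F2 | step 8 | 2-[5-(benzyloxy)-1H-indol-3-yl]-3,6-dichloro-5-(6-methoxy-1H-indol-3-yl)-1,4-benzoquinone | O=C1C(c2c[nH]c3ccc(OCc4ccccc4)cc23)=C(Cl)C(=O)C(c2c[nH]c3cc(OC)ccc23)=C1Cl
F3 | step 8 | 2-[5-(benzyloxy)-1H-indol-3-yl]-3,6-dimethoxy-5-(6-methoxy-1H-indol-3-yl)-1,4-benzoquinone | O=C1C(c2c[nH]c3ccc(OCc4ccccc4)cc23)=C(OC)C(=O)C(c2c[nH]c3cc(OC)ccc23)=C1OC
F4 | step 8 | 2-[5-(benzyloxy)-1H-indol-3-yl]-3,6-dimethoxy-5-(6-methoxy-1H-indol-3-yl)benzene-1,4-diol | Oc1c(-c2c[nH]c3ccc(OCc4ccccc4)cc23)c(OC)c(O)c(-c2c[nH]c3cc(OC)ccc23)c1OC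
F5 | step 5 | methoxymethyllithium | [Li]COC
F6 | step 5 | lithium pentacarbonyl(methoxyacetyl)chromate | [Li+].[O-]C(COC)=[Cr](=C=O)(=C=O)(=C=O)(=C=O)=C=O
F7 | step 5 | pentacarbonyl(1,2-dimethoxyethylidene)chromium | COCC(OC)=[Cr](=C=O)(=C=O)(=C=O)(=C=O)=C=O
F8 | step 7 | 2-methoxy-1-(6-methoxy-1H-indol-3-yl)ethanone | COCC(=O)c1c[nH]c2cc(OC)ccc12
F9 | step 7 | 2-methoxy-1-(6-methoxy-1-tosylindol-3-yl)ethanone | COCC(=O)c1cn(S(=O)(=O)c2ccc(C)cc2)c2cc(OC)ccc12
F10 | step 7 | (Z)-2-methoxy-1-(6-methoxy-1-tosylindol-3-yl)ethenyl trifluoromethanesulfonate | CO/C=C(\OS(=O)(=O)C(F)(F)F)c1cn(S(=O)(=O)c2ccc(C)cc2)c2cc(OC)ccc12
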